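If the rate of making target followed starting material, it would fade at starting material's pace, so we compare the two clocks in the earlier runs.

| setting | east | south | flask |
|---|---|---|---|
| starting material | 0.070 M | 0.11 M | 0.050 M |
| second substrate | 2 equiv | 2 equiv | 2.00 equiv |
| free enzyme | 0.02 mol% | 0.02 mol% | 0.02 mol% |
| remark | run made earlier | run made earlier |  |

| run | time / min | target / % | starting material / % |
|---|---|---|---|
| east | 0.667 | 6.5 | 93.3 |
| east | 1.50 | 13.4 | 87.5 |
| east | 3.00 | 20.2 | 79.5 |
| east | 5.00 | 26.4 | 73.1 |
| south | 1.33 | 14.2 | 86.3 |
| south | 2.50 | 21.0 | 79.4 |
| south | 4.00 | 25.8 | 74.3 |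
| south | 5.00 | 28.1 | 71.4 |

(standard deviation of a reading: 0.3 percentage points)

- apparent order in second substrate when 30% of the starting material are converted (percent change of the rate of making target for one percent more second substrate charged)

In the east run, the rate falls 3.14-fold from the first interval to the last. That gives a rate half-time, the time in which the rate of making target halves, of 2.22 min. Starting material's half-time reads 12.3 min, so the rate fades faster than starting material. The richer south run reads 1.73 min, shorter than east. Taken one to one, target accounts for 13.2% of east's second substrate charge by 5.00 min. Our own reckoning is that second substrate also disappears by another route and that the rate follows it, which puts the order near 1.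

The forecast says 0.5, on other grounds: “That points to product inhibition”.

The flask gives 1.0.

    starting material + free enzyme ⇌ first complex (K = 5.29 M⁻¹, k = 6260 M⁻¹ s⁻¹)
    first complex → loaded enzyme + first product (k = 89.2 s⁻¹)
    second substrate + loaded enzyme ⇌ second complex (K = 10.0 M⁻¹, k = 4600 M⁻¹ s⁻¹)
    second complex → free enzyme + target (k = 32.5 s⁻¹)
    2 second substrate → self-condensation product (k = 0.128 M⁻¹ s⁻¹)

In the flask, second substrate goes from 14.7% of its charge at 3.00 min to 6.19% at 6.00 min, a half-time of 2.40 min over that span, beside a rate half-time of 2.46 min reckoned from the flask's target as the 2.22 min was in east. At 8.64 min, 90.1% of the flask's catalyst is loaded enzyme, the resting state, and 1.04% is first complex.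

The runs were computed with constants of no real substance, and the scatter is random.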